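## Structural features

The target is a tetracyclic flavone. Ring A (C4a–C8a) carries a hydrogen-bonded 5-OH, a 7-OMe and, between them at C6, an (E)-3-methylbut-1-enyl chain. Ring C is the γ-pyranone O1–C2–C3–C4–C4a–C8a, and ring B (C1′–C6′) carries the 4′-OH. A seven-membered oxepine (C2, C3, C9, C10, O11, C2′, C1′) bridges C3 and C2′; it shares the C2–C3 bond with ring C and the C1′–C2′ bond with ring B. C10 is the only stereocentre (S) and has no stereogenic neighbour; it sits between O11, the C9 methylene and the quaternary carbon that bears the hydroperoxide. The only other stereo-element is the E alkene at C6. The fragile groups are the tertiary hydroperoxide (reduced by phosphines and low-valent metals, rearranged by strong acid), the conjugated disubstituted alkene, and the distinction between 5-OH and 7-OMe. The real difficulty is timing: the O–O group has to come from a radical hydroperoxidation that would not reliably tell two alkenes apart, while the C6 alkene calls for palladium chemistry that peroxides tolerate poorly. Building the oxepine around a single aryl-ether stereocentre is the second problem. The key step uses the C2–C3 edge common to pyranone and oxepine as a masked carbonyl/α-methylene pair: a 1-benzoxepin-5-one that already holds ring B, O11, C10, C9, C3 and C2 is annulated with a 2-fluorobenzoyl unit that brings C4 and ring A and, by loss of fluoride, the O1–C8a bond.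

## Logic of the disconnections

20 ⇒ 19. The two O–Si bonds (peroxide oxygen and 4′-oxygen) are cut first. The hydroperoxide and the ring B phenol then stay masked through all metal chemistry. The forward step needs a fluoride source mild enough to leave the O–O bond alone.

19 ⇒ 18. The C6–alkenyl bond is cut because an sp2–sp2 bond of defined E geometry is best made by cross-coupling of an aryl iodide with an alkenylboron reagent. The side chain becomes a commercial reagent. The demand is that zerovalent palladium, ligand and base leave the silyl peroxide untouched.

18 ⇒ 17. The C6–I bond is cut. C6 is the only position ortho to the free 5-OH, and that is the handle for regiocontrol against C8 and ring B. The forward iodination must be buffered so that the silyl peroxide is not solvolysed.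

17 ⇒ 16. The C–OO bond at the tertiary carbon is cut back to an isopropenyl group. A 1,1-disubstituted alkene is the natural precursor of a tertiary hydroperoxide by Markovnikov radical oxygenation, and doing this while it is the only isolated alkene removes the chemoselectivity problem. The demand is that O2 traps the tertiary radical faster than the neighbouring aryloxy group is lost.

16 ⇒ 15. The O5–CH3 bond is cut. A methyl ether survives acid chloride and amide-base chemistry, and its peri relation to C4=O allows chelation-controlled removal beside the 7-OMe. The Lewis acid must spare the allylic C10–O11 ether and the silyl ether.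

15 ⇒ 10 + 13 (through 14). C3–C4 and O1–C8a are cut. This removes the pyranone and divides the tetracycle into a chiral bicyclic ketone and an achiral aroyl chloride of similar size. The forward step needs C- rather than O-acylation and displacement of fluoride, not methoxide.

13 ⇒ 12 ⇒ 11. These are functional-group changes only (C–Cl, then the aldehyde C–H to C–OH), reaching a commercial aldehyde with the substitution pattern in place.

10 ⇒ 8 (through 9). The aryl–carbonyl bond (the future C1′–C2 bond) is cut. An aryllithium generated from a bromide fixes the ring position unambiguously, and an N-methoxy-N-methyl amide stops at the ketone. The seven-membered ring becomes an open aryl ether. The demand is halogen–metal exchange faster than attack of the alkyllithium on the amide.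

8 ⇒ 2 + 7. The O11–C10 bond is cut. This separates the aromatic part from the chiral chain and passes the stereocentre to a secondary allylic alcohol. The forward etherification must proceed by clean SN2 inversion without allylic transposition.

2 ⇒ 1. One O–Si bond is cut. The demand is selective silylation of the hydroxyl para to bromine.

7 ⇒ 6 ⇒ 4 ⇒ 3. The carbinol C–H is cut (catalytic enantioselective ketone reduction), then the amide C–N bond, then the bond between the ketone carbon and the isopropenyl group. This leads to a cyclic anhydride and an alkenyl Grignard reagent. The reduction must deliver hydride to one face of an enone without touching the alkene or the amide.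

## Other disconnections considered

Alternative 1: The cut is C2–C1′, so the oxepine is closed last on a finished chromone. The open aryl ether A2 has a free C2–H and a side chain that already carries O11, ring B and a C(CH3)2CO2CH3 group at C10. With Pd(OAc)2, AgOAc and pivalic acid, divalent palladium would metalate C2 and then the ring B C–H para to the silyloxy group; reductive elimination would give A1, and the silver salt would return zerovalent palladium to the divalent state.
- In favour: no halogen or organometallic handle is needed, the chromone C2–H is the most reactive C–H of the heterocycle, and A2 and A1 contain no alkene and no allylic ether.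
- Against: ring B offers two C–H bonds ortho to O11, and only the bulk of the silyl group steers the metal away from the one between the two oxygens. The conditions are hot and oxidising with a free 5-OH. The ester must later become the hydroperoxide (hydrolysis of a neopentyl-type ester, then radical decarboxylative oxygenation), and C6 still needs iodination and coupling.
- Comparison: on structure the plans mirror each other (pyranone onto oxepine here, oxepine onto pyranone there). On mechanism the fluoride in 13 fixes the ring-closure site beyond doubt, whereas the C–H coupling relies on a steric bias. On step economy the alternative is the better up to A1 and is equal for the C6 work, but it is clearly longer for the peroxide. It is also the better in never exposing an allylic C–O bond to Mitsunobu or Lewis-acid conditions.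

Alternative 2: The cuts are C1′–C2′ and C5′–C6′, so ring B and the oxepine are made together. In A4 a 2-ethynylchromone carries at C3 a chain ending in a 1-alkoxy-1,3-bis(silyloxy)diene whose alkoxy oxygen is O11. Intramolecular [4+2] addition, loss of silanol and desilylation would give A3.
- In favour: the tether and the electronics agree, since the nucleophilic CH2 terminus of the diene meets the alkyne carbon remote from C2. Two rings form at once, the 4′-OH emerges free, and the C6 chain is already present.
- Against: A4 is the silyl ketene acetal of an allylic ester, so a [3,3] ester-enolate rearrangement across the isopropenyl group competes directly with the cycloaddition. The tether closes a seven-membered ring in the transition state. The ynone is a strong acceptor for any nucleophile present when the diene is generated. A3 has two alkenes and free phenols, so the hydroperoxidation that remains is the unsolved selectivity problem that the chosen plan avoids by oxidising 16.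
- Comparison: the alternative is the better in convergence and in the number of steps after the key step (one or two against five). It is weaker in the stability of its substrate, the certainty of the ring-forming mechanism, and the final oxidation.

Alternative 3: The cut is O11–C2′. Carbinol A6, a 2′-fluoroflavone with the C10 hydroxyl free, would be converted with KN(SiMe3)2 into its potassium alkoxide, which displaces fluoride to give A5.
- In favour: the C10–O bond is never broken, so the configuration set in A6 is retained. This is better than an inversion at an allylic centre. The fluoride is ortho to the carbon attached to the electron-poor C2.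
- Against: the alkoxide can instead add to C2 through a five-membered transition state and open the pyranone, a kinetically easier closure than the seven-membered one. Activation by a vinylogous carbonyl is weaker than by the ketone used in the chosen plan. The aryl silyl ether is exposed to a hard alkoxide. A5 again has both alkenes.
- Comparison: on structure both plans finish the ring system by an intramolecular fluoride displacement and are equal in that respect. On mechanism the chosen closure is six-membered, uses a soft diketonate oxygen and has no competing electrophile. On step economy the alternative is about equal before the key step and shorter after it, but only if the two alkenes can be told apart in the peroxidation.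

Key step: step 9

Remarks on the chemistry:
- The ring B phenol is carried as a triisopropylsilyl ether instead of a tert-butyldimethylsilyl ether. It stands up better to t-BuLi, to LiN(SiMe3)2 with liberated fluoride, to BCl3 and to the basic coupling, and it screens C3′ and C5′ during iodination.
- C10 is S in 20 and, because the ranking O > isopropenyl or peroxy-bearing carbon > CH2 > H never changes, S in every compound from 8 onwards. Alcohol 7 is R because step 5 inverts.
- "Oxepinoflavone" means the flavone in which C3 and C2′ are joined by C9H2–C10H–O11 (C9 on C3, O11 on C2′); flavone locants are used.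
- Isopropenylmagnesium bromide, the oxazaborolidine catalyst, benzyltrimethylammonium dichloroiodate and (E)-3-methylbut-1-enylboronic acid pinacol ester are taken to be commercial.

## Route

Step 1
Reactants: 1 4-bromoresorcinol
Product: 2 2-bromo-5-(triisopropylsilyloxy)phenol
Conditions: TIPSCl (1.0 equiv), imidazole, DMF, 0 °C
Reagents that add atoms: chlorotriisopropylsilane, CC(C)[Si](Cl)(C(C)C)C(C)C
Why: Silyl ether formation; the hydroxyl para to bromine is unhindered whereas the other is flanked by bromine and hydrogen-bonded to it, so one equivalent of the bulky silyl chloride should take the para hydroxyl.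

Step 2
Reactants: 3 succinic anhydride
Product: 4 5-methyl-4-oxohex-5-enoic acid
Conditions: CH2=C(CH3)MgBr (1.0 equiv), THF, −78 to −20 °C; then aq. HCl
Reagents that add atoms: isopropenylmagnesium bromide, CC(=C)[Mg]Br
Why: Acyl substitution of a cyclic anhydride by a Grignard reagent; at low temperature with one equivalent the ring-opened magnesium carboxylate is a poor electrophile, so the γ-keto acid should form without much second addition.

Step 3
Reactants: 4 5-methyl-4-oxohex-5-enoic acid
Product: 6 N-methoxy-N,5-dimethyl-4-oxohex-5-enamide, via acyl imidazolide 5 (not isolated)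
Conditions: CDI, CH2Cl2, rt; then MeNHOMe·HCl, rt
Reagents that add atoms: N,O-dimethylhydroxylamine hydrochloride, CNOC.Cl; 1,1′-carbonyldiimidazole, O=C(n1ccnc1)n1ccnc1 (its imidazole stays only in 5)
Why: Weinreb amide formation through the acyl imidazolide; the weakly basic amine attacks the activated acyl group much faster than it adds to the α-substituted enone.

Step 4
Reactants: 6 N-methoxy-N,5-dimethyl-4-oxohex-5-enamide
Product: 7 (R)-4-hydroxy-N-methoxy-N,5-dimethylhex-5-enamide
Conditions: (S)-1-methyl-3,3-diphenyl-tetrahydro-1H,3H-pyrrolo[1,2-c][1,3,2]oxazaborole (cat.), catecholborane, toluene, −78 °C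
Reagents that add atoms: none
Why: Corey–Bakshi–Shibata reduction; the ketone binds the catalyst boron anti to the larger isopropenyl group, so the (S)-catalyst should give the R carbinol (the same sense as acetophenone to (R)-1-phenylethanol), and catecholborane at −78 °C reduces 1,2 without touching the alkene or the amide.

Step 5
Reactants: 2 2-bromo-5-(triisopropylsilyloxy)phenol; 7 (R)-4-hydroxy-N-methoxy-N,5-dimethylhex-5-enamide
Product: 8 (S)-4-[2-bromo-5-(triisopropylsilyloxy)phenoxy]-N-methoxy-N,5-dimethylhex-5-enamide
Conditions: PPh3, DIAD, toluene, 0 °C to rt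
Reagents that add atoms: none
Why: Mitsunobu etherification; the acidic ortho-bromophenol displaces the oxyphosphonium group by SN2 with inversion, so the R carbinol becomes the S aryl ether.

Step 6
Reactants: 8 (S)-4-[2-bromo-5-(triisopropylsilyloxy)phenoxy]-N-methoxy-N,5-dimethylhex-5-enamide
Product: 10 (S)-2-isopropenyl-8-(triisopropylsilyloxy)-3,4-dihydro-1-benzoxepin-5(2H)-one, via aryllithium 9 (not isolated)
Conditions: t-BuLi (2.1 equiv), THF, −78 °C; then H2O
Reagents that add atoms: none
Why: Parham cyclisation; bromine–lithium exchange outruns attack of t-BuLi on the amide, the aryllithium adds intramolecularly to the Weinreb amide, and the chelated tetrahedral intermediate releases the seven-membered ketone only on quench, so there is no over-addition and the stereocentre (no acidic hydrogen) is untouched.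

Step 7
Reactants: 11 2-fluoro-4,6-dimethoxybenzaldehyde
Product: 12 2-fluoro-4,6-dimethoxybenzoic acid
Conditions: NaClO2, NaH2PO4, 2-methyl-2-butene, t-BuOH–H2O, rt
Reagents that add atoms: sodium chlorite, [Na+].[O-]Cl=O
Why: Pinnick oxidation; chlorous acid oxidises the aldehyde and 2-methyl-2-butene traps the hypochlorous acid that would otherwise chlorinate the electron-rich ring.

Step 8
Reactants: 12 2-fluoro-4,6-dimethoxybenzoic acid
Product: 13 2-fluoro-4,6-dimethoxybenzoyl chloride
Conditions: (COCl)2, DMF (cat.), CH2Cl2, 0 °C to rt; used crude
Reagents that add atoms: oxalyl chloride, O=C(Cl)C(=O)Cl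
Why: Acid chloride formation under Vilsmeier-type catalysis; the by-products are gases, and the crude chloride is used at once.

Step 9
Reactants: 10 (S)-2-isopropenyl-8-(triisopropylsilyloxy)-3,4-dihydro-1-benzoxepin-5(2H)-one; 13 2-fluoro-4,6-dimethoxybenzoyl chloride
Product: 15 (10S)-10-isopropenyl-5,7-dimethoxy-4′-(triisopropylsilyloxy)oxepinoflavone, via aroyl diketone 14 (not isolated)
Conditions: LiN(SiMe3)2 (2.2 equiv), THF, −78 °C; 13, −78 °C to rt; then 65 °C
Reagents that add atoms: none
Why: LiN(SiMe3)2 deprotonates the only enolisable position of 10 (the methylene next to the carbonyl, the future C3), and the lithium enolate attacks 13 at carbon to give diketone 14, which the second equivalent of base converts at once into its chelated enolate. On warming, the enolate oxygen on the former ketone carbon (future C2) adds to the fluorine-bearing ring carbon, activated by the ortho aroyl carbonyl (future C4), and the adduct expels fluoride; this addition–elimination SNAr closes the six-membered pyranone by ipso attack through a six-membered transition state. The closest known reaction type is the one-pot chromone and flavone synthesis from ketone enolates and 2-fluorobenzoyl chlorides. No stereocentre is created: C3 ends as an sp2 carbon, and C10 lies two atoms from the enolate and carries no acidic hydrogen, so its S configuration is kept. Three selectivities are needed. C- over O-acylation is favoured by the lithium counter-ion and by the second equivalent of base, because any enol ester can pass its acyl group to remaining enolate and the diketonate is the thermodynamic sink. Fluoride leaves in preference to the ortho methoxide because of its far greater nucleofugality in SNAr. Survival of the aryl silyl ether rests on the triisopropylsilyl group and on the insolubility of LiF in THF.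

Step 10
Reactants: 15 (10S)-10-isopropenyl-5,7-dimethoxy-4′-(triisopropylsilyloxy)oxepinoflavone
Product: 16 (10S)-5-hydroxy-10-isopropenyl-7-methoxy-4′-(triisopropylsilyloxy)oxepinoflavone
Conditions: BCl3 (1.3 equiv), CH2Cl2, −78 to −20 °C; aq. NaHCO3
Reagents that add atoms: none
Why: Chelation-controlled Lewis-acid ether cleavage; BCl3 binds between the C4 carbonyl and the peri 5-methoxy oxygen and chloride removes only that methyl group, while at low temperature and small excess the aryl silyl ether and the weakly basic O11 should be spared.

Step 11
Reactants: 16 (10S)-5-hydroxy-10-isopropenyl-7-methoxy-4′-(triisopropylsilyloxy)oxepinoflavone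
Product: 17 (10S)-5-hydroxy-7-methoxy-10-[2-(triethylsilylperoxy)propan-2-yl]-4′-(triisopropylsilyloxy)oxepinoflavone
Conditions: Co(acac)2 (cat.), Et3SiH, O2 (1 atm), ClCH2CH2Cl, rt
Reagents that add atoms: triethylsilane, CC[SiH](CC)CC; dioxygen, O=O
Why: Mukaiyama–Isayama hydroperoxysilylation; a cobalt hydride passes a hydrogen atom to the terminal CH2 of the only isolated alkene, O2 traps the tertiary radical and the peroxyl is silylated, so the Markovnikov silyl peroxide forms without a new stereocentre and without involving C10; the tetrasubstituted, electron-poor C2=C3 bond does not react.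

Step 12
Reactants: 17 (10S)-5-hydroxy-7-methoxy-10-[2-(triethylsilylperoxy)propan-2-yl]-4′-(triisopropylsilyloxy)oxepinoflavone
Product: 18 (10S)-5-hydroxy-6-iodo-7-methoxy-10-[2-(triethylsilylperoxy)propan-2-yl]-4′-(triisopropylsilyloxy)oxepinoflavone
Conditions: BnMe3N(ICl2), CaCO3, CH2Cl2–MeOH, rt
Reagents that add atoms: benzyltrimethylammonium dichloroiodate, C[N+](C)(C)Cc1ccccc1.Cl[I-]Cl
Why: Electrophilic aromatic iodination; with 5-OH free, C6 is the only position ortho to a free phenol and this reagent is known to iodinate 5-hydroxy-7-alkoxyflavones there, CaCO3 takes up the HCl so the silyl peroxide is not solvolysed, and the bulky silyl ether screens C3′ and C5′.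

Step 13
Reactants: 18 (10S)-5-hydroxy-6-iodo-7-methoxy-10-[2-(triethylsilylperoxy)propan-2-yl]-4′-(triisopropylsilyloxy)oxepinoflavone
Product: 19 (10S)-5-hydroxy-7-methoxy-6-[(E)-3-methylbut-1-enyl]-10-[2-(triethylsilylperoxy)propan-2-yl]-4′-(triisopropylsilyloxy)oxepinoflavone
Conditions: (E)-i-PrCH=CH–B(pin), PdCl2(dppf) (cat.), K3PO4, THF–H2O (20:1), 40 °C
Reagents that add atoms: (E)-3-methylbut-1-enylboronic acid pinacol ester, CC(C)/C=C/B1OC(C)(C)C(C)(C)O1
Why: Suzuki–Miyaura coupling; oxidative addition of the aryl iodide to zerovalent palladium, transmetalation of the alkenylboronate with retention of the E geometry and reductive elimination, while the chelating diphosphine leaves no free phosphine to reduce the O–O bond and the tertiary silyl peroxide has no α-hydrogen for base- or metal-induced fragmentation.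

Step 14
Reactants: 19 (10S)-5-hydroxy-7-methoxy-6-[(E)-3-methylbut-1-enyl]-10-[2-(triethylsilylperoxy)propan-2-yl]-4′-(triisopropylsilyloxy)oxepinoflavone
Product: 20 (10S)-5,4′-dihydroxy-10-(2-hydroperoxypropan-2-yl)-7-methoxy-6-[(E)-3-methylbut-1-enyl]oxepinoflavone (CNP0171472.1)
Conditions: Bu4NF, AcOH, THF, 0 °C
Reagents that add atoms: none
Why: Fluoride-mediated desilylation; buffered fluoride cleaves the O–Si bond of the peroxide and the aryl silyl ether without reducing or rearranging the tertiary hydroperoxide, giving the target.

## Compound list

1 | 4-bromoresorcinol | Oc1ccc(Br)c(O)c1 | starting material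
2 | 2-bromo-5-(triisopropylsilyloxy)phenol | Oc1cc(O[Si](C(C)C)(C(C)C)C(C)C)ccc1Br | intermediate
3 | succinic anhydride | O=C1CCC(=O)O1 | starting material
4 | 5-methyl-4-oxohex-5-enoic acid | CC(=C)C(=O)CCC(=O)O | intermediate
5 | 1-(imidazol-1-yl)-5-methylhex-5-ene-1,4-dione (acyl imidazolide of 4) | CC(=C)C(=O)CCC(=O)n1ccnc1 | intermediate
6 | N-methoxy-N,5-dimethyl-4-oxohex-5-enamide | CON(C)C(=O)CCC(=O)C(C)=C | intermediate
7 | (R)-4-hydroxy-N-methoxy-N,5-dimethylhex-5-enamide | CON(C)C(=O)CC[C@H](C(C)=C)O | intermediate
8 | (S)-4-[2-bromo-5-(triisopropylsilyloxy)phenoxy]-N-methoxy-N,5-dimethylhex-5-enamide | CON(C)C(=O)CC[C@@H](C(C)=C)Oc1cc(O[Si](C(C)C)(C(C)C)C(C)C)ccc1Br | intermediate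
9 | aryllithium from 8 (lithium in place of bromine) | CON(C)C(=O)CC[C@@H](C(C)=C)Oc1cc(O[Si](C(C)C)(C(C)C)C(C)C)ccc1[Li] | intermediate
10 | (S)-2-isopropenyl-8-(triisopropylsilyloxy)-3,4-dihydro-1-benzoxepin-5(2H)-one | O=C1CC[C@@H](C(C)=C)Oc2cc(O[Si](C(C)C)(C(C)C)C(C)C)ccc12 | intermediate
11 | 2-fluoro-4,6-dimethoxybenzaldehyde | COc1cc(F)c(C=O)c(OC)c1 | starting material
12 | 2-fluoro-4,6-dimethoxybenzoic acid | COc1cc(F)c(C(=O)O)c(OC)c1 | intermediate
13 | 2-fluoro-4,6-dimethoxybenzoyl chloride | COc1cc(F)c(C(=O)Cl)c(OC)c1 | intermediate
14 | (2S)-4-(2-fluoro-4,6-dimethoxybenzoyl)-2-isopropenyl-8-(triisopropylsilyloxy)-3,4-dihydro-1-benzoxepin-5(2H)-one (present as its lithium enolate; C4 not defined) | COc1cc(F)c(C(=O)C2C[C@@H](C(C)=C)Oc3cc(O[Si](C(C)C)(C(C)C)C(C)C)ccc3C2=O)c(OC)c1 | intermediate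
15 | (10S)-10-isopropenyl-5,7-dimethoxy-4′-(triisopropylsilyloxy)oxepinoflavone | COc1cc(OC)c2c(c1)oc1c(c2=O)C[C@@H](C(C)=C)Oc2cc(O[Si](C(C)C)(C(C)C)C(C)C)ccc2-1 | intermediate
16 | (10S)-5-hydroxy-10-isopropenyl-7-methoxy-4′-(triisopropylsilyloxy)oxepinoflavone | COc1cc(O)c2c(c1)oc1c(c2=O)C[C@@H](C(C)=C)Oc2cc(O[Si](C(C)C)(C(C)C)C(C)C)ccc2-1 | intermediate
17 | (10S)-5-hydroxy-7-methoxy-10-[2-(triethylsilylperoxy)propan-2-yl]-4′-(triisopropylsilyloxy)oxepinoflavone | COc1cc(O)c2c(c1)oc1c(c2=O)C[C@@H](C(C)(C)OO[Si](CC)(CC)CC)Oc2cc(O[Si](C(C)C)(C(C)C)C(C)C)ccc2-1 | intermediate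
18 | 6-iodo derivative of 17 | COc1c(I)c(O)c2c(c1)oc1c(c2=O)C[C@@H](C(C)(C)OO[Si](CC)(CC)CC)Oc2cc(O[Si](C(C)C)(C(C)C)C(C)C)ccc2-1 | intermediate
19 | 6-[(E)-3-methylbut-1-enyl] derivative of 17 | COc1c(/C=C/C(C)C)c(O)c2c(c1)oc1c(c2=O)C[C@@H](C(C)(C)OO[Si](CC)(CC)CC)Oc2cc(O[Si](C(C)C)(C(C)C)C(C)C)ccc2-1 | intermediate
20 | (10S)-5,4′-dihydroxy-10-(2-hydroperoxypropan-2-yl)-7-methoxy-6-[(E)-3-methylbut-1-enyl]oxepinoflavone (CNP0171472.1) | COc1cc2oc3c(c(=O)c2c(O)c1/C=C/C(C)C)C[C@@H](C(C)(C)OO)Oc1cc(O)ccc1-3 | target

## Step count and least certain steps

Total: 14 steps. Longest linear sequence: 11 steps (steps 2, 3, 4, 5, 6, 9, 10, 11, 12, 13, 14, from succinic anhydride).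

Step 9 (key step). Most likely to go wrong: acylation of the enolate at oxygen by the doubly ortho-substituted aroyl chloride, followed by only slow acyl transfer to carbon, and slow fluoride displacement because two methoxy groups enrich the ring. Fallback: set out from 10 and 11. The lithium enolate of 10 is added to aldehyde 11, which can react only at carbon, to give the β-hydroxy ketone F1. Dess–Martin oxidation then gives diketone 14, now isolated, and K2CO3 in DMF at 80 °C closes the pyranone by the same fluoride displacement, returning to the route at 15.

Step 13. Most likely to go wrong: base-induced loss of the silyl group from the peroxide, after which the peroxide anion oxidises the boronate or the O–O bond is reduced at zerovalent palladium. Fallback: set out from 18 and couple without base, water or boron by a Stille reaction. 3-Methylbut-1-yne is hydrostannylated (Bu3SnH, PdCl2(PPh3)2) to (E)-tributyl(3-methylbut-1-enyl)stannane F2, which is coupled with 18 using Pd2(dba)3 and AsPh3 in N-methylpyrrolidone at 40 °C, returning at 19.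

Step 12. Most likely to go wrong: solvolytic loss of the triethylsilyl group from the peroxide in the methanolic, HCl-generating medium, together with some attack at C8. Fallback: set out from 16 and iodinate before the peroxide exists. The iodine–morpholine complex in CH2Cl2 iodinates through the phenoxide, and in the absence of a nucleophilic solvent the isolated alkene forms only a reversible iodonium ion; this gives the 6-iodo isopropenyl compound F3. The conditions of step 11 then convert F3 into 18.

Step 10. Most likely to go wrong: Lewis-acid ionisation of the allylic C10–O11 bond (opening of the oxepine) or loss of the silyl ether, if BCl3 does not stay at the chelating site. Fallback: take the Lewis-acid step out of the late stage by starting from 11.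
- BCl3 removes the methyl group ortho to the formyl group, giving 2-fluoro-6-hydroxy-4-methoxybenzaldehyde F4.
- MOMCl with i-Pr2NEt gives the methoxymethyl ether F5.
- Aldol addition of the lithium enolate of 10 to F5 gives the β-hydroxy ketone F6.
- Dess–Martin oxidation gives the diketone F7.
- K2CO3 in DMF gives the 5-methoxymethoxy oxepinoflavone F8.
- Dilute HCl in MeOH–THF at rt hydrolyses the acetal and returns to the route at 16.

Step 5. Most likely to go wrong: partial allylic transposition or ionisation of the allylic oxyphosphonium ion, which erodes the enantiomeric purity and gives a regioisomeric ether, made worse by the hindered ortho-bromophenol. Fallback: set out from 6 and form the O11–C bond on the aromatic side with retention.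
- Reduction of 6 with the (R)-oxazaborolidine gives the (S)-hydroxy amide F9.
- Silylation of commercial 4-bromo-3-fluorophenol gives (4-bromo-3-fluorophenoxy)triisopropylsilane F10.
- Bromine–magnesium exchange of F10 (i-PrMgCl·LiCl) and addition to the magnesium alkoxide of F9 gives the γ-hydroxy aryl ketone F11.
- K2CO3 in DMF lets the alkoxide displace the fluoride ortho to the ketone, closing the oxepinone without touching the C–O bond at the stereocentre and returning at 10.

## Further compounds

F1 | step 9 | (2S)-4-[(2-fluoro-4,6-dimethoxyphenyl)(hydroxy)methyl]-2-isopropenyl-8-(triisopropylsilyloxy)-3,4-dihydro-1-benzoxepin-5(2H)-one (new centres not defined) | COc1cc(F)c(C(O)C2C[C@@H](C(C)=C)Oc3cc(O[Si](C(C)C)(C(C)C)C(C)C)ccc3C2=O)c(OC)c1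
F2 | step 13 | (E)-tributyl(3-methylbut-1-enyl)stannane | CCCC[Sn](CCCC)(CCCC)/C=C/C(C)C
F3 | step 12 | (10S)-5-hydroxy-6-iodo-10-isopropenyl-7-methoxy-4′-(triisopropylsilyloxy)oxepinoflavone | COc1c(I)c(O)c2c(c1)oc1c(c2=O)C[C@@H](C(C)=C)Oc2cc(O[Si](C(C)C)(C(C)C)C(C)C)ccc2-1
F4 | step 10 | 2-fluoro-6-hydroxy-4-methoxybenzaldehyde | COc1cc(O)c(C=O)c(F)c1
F5 | step 10 | 2-fluoro-4-methoxy-6-(methoxymethoxy)benzaldehyde | COCOc1cc(OC)cc(F)c1C=O
F6 | step 10 | (2S)-4-{[2-fluoro-4-methoxy-6-(methoxymethoxy)phenyl](hydroxy)methyl}-2-isopropenyl-8-(triisopropylsilyloxy)-3,4-dihydro-1-benzoxepin-5(2H)-one (new centres not defined) | COCOc1cc(OC)cc(F)c1C(O)C1C[C@@H](C(C)=C)Oc2cc(O[Si](C(C)C)(C(C)C)C(C)C)ccc2C1=O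
F7 | step 10 | (2S)-4-[2-fluoro-4-methoxy-6-(methoxymethoxy)benzoyl]-2-isopropenyl-8-(triisopropylsilyloxy)-3,4-dihydro-1-benzoxepin-5(2H)-one | COCOc1cc(OC)cc(F)c1C(=O)C1C[C@@H](C(C)=C)Oc2cc(O[Si](C(C)C)(C(C)C)C(C)C)ccc2C1=O
F8 | step 10 | (10S)-10-isopropenyl-7-methoxy-5-(methoxymethoxy)-4′-(triisopropylsilyloxy)oxepinoflavone | COCOc1cc(OC)cc2oc3c(c(=O)c12)C[C@@H](C(C)=C)Oc1cc(O[Si](C(C)C)(C(C)C)C(C)C)ccc1-3
F9 | step 5 | (S)-4-hydroxy-N-methoxy-N,5-dimethylhex-5-enamide | CON(C)C(=O)CC[C@@H](C(C)=C)O
F10 | step 5 | (4-bromo-3-fluorophenoxy)triisopropylsilane | CC(C)[Si](Oc1ccc(Br)c(F)c1)(C(C)C)C(C)C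
F11 | step 5 | (S)-1-[2-fluoro-4-(triisopropylsilyloxy)phenyl]-4-hydroxy-5-methylhex-5-en-1-one | O=C(CC[C@@H](C(C)=C)O)c1ccc(O[Si](C(C)C)(C(C)C)C(C)C)cc1F
A1 | alternative 1 | (10S)-5-hydroxy-7-methoxy-10-(1-methoxy-2-methyl-1-oxopropan-2-yl)-4′-(triisopropylsilyloxy)oxepinoflavone | COc1cc2oc3c(c(=O)c2c(O)c1)C[C@@H](C(C)(C)C(=O)OC)Oc1cc(O[Si](C(C)C)(C(C)C)C(C)C)ccc1-3
A2 | alternative 1 | methyl (3S)-4-(5-hydroxy-7-methoxy-4-oxochromen-3-yl)-2,2-dimethyl-3-[3-(triisopropylsilyloxy)phenoxy]butanoate | COc1cc2occ(C[C@@H](C(C)(C)C(=O)OC)Oc3cccc(O[Si](C(C)C)(C(C)C)C(C)C)c3)c(=O)c2c(O)c1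
A3 | alternative 2 | (10S)-5,4′-dihydroxy-10-isopropenyl-7-methoxy-6-[(E)-3-methylbut-1-enyl]oxepinoflavone | COc1cc2oc3c(c(=O)c2c(O)c1/C=C/C(C)C)C[C@@H](C(C)=C)Oc1cc(O)ccc1-3
A4 | alternative 2 | 2-ethynyl-7-methoxy-6-[(E)-3-methylbut-1-enyl]-5-(trimethylsilyloxy)chromone bearing at C3 the (2S)-2-[1,3-bis(trimethylsilyloxy)buta-1,3-dienyloxy]-3-methylbut-3-enyl chain | COc1cc2oc(C#C)c(C[C@@H](C(C)=C)OC(O[Si](C)(C)C)=CC(=C)O[Si](C)(C)C)c(=O)c2c(O[Si](C)(C)C)c1/C=C/C(C)C
A5 | alternative 3 | (10S)-4′-(tert-butyldimethylsilyloxy)-10-isopropenyl-7-methoxy-5-(methoxymethoxy)-6-[(E)-3-methylbut-1-enyl]oxepinoflavone | COc1cc2oc3c(c(=O)c2c(OCOC)c1/C=C/C(C)C)C[C@@H](C(C)=C)Oc1cc(O[Si](C)(C)C(C)(C)C)ccc1-3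
A6 | alternative 3 | 2-[4-(tert-butyldimethylsilyloxy)-2-fluorophenyl]-3-[(2S)-2-hydroxy-3-methylbut-3-enyl]-7-methoxy-5-(methoxymethoxy)-6-[(E)-3-methylbut-1-enyl]chromone | COc1cc2oc(-c3ccc(O[Si](C)(C)C(C)(C)C)cc3F)c(C[C@H](O)C(C)=C)c(=O)c2c(OCOC)c1/C=C/C(C)C
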